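The readings are simulated on assumed constants.

How much target stands in the flask after 2.5 d, and which change is worth making?

| flask | starting material | gas phase | free catalyst | impurity | remark | time |
|---|---|---|---|---|---|---|
| Saturday's | 0.067 M | 56 mM (held) | 0.86 mol% | 0.16 mM | run made earlier |  |
| Thursday's | 0.15 M | 56 mM (held) | 0.86 mol% | 0.16 mM | run made earlier |  |
| flask | 0.10 M | 56 mM (held) | 0.86 mol% | 0.16 mM |  | 2.5 d |

| Saturday's: time / h | Saturday's: target / % | Thursday's: time / h | Thursday's: target / % |
|---|---|---|---|
| 10.0 | 23.9 | 10.0 | 12.3 |
| 20.0 | 48.6 | 20.0 | 25.6 |
| 30.0 | 71.6 | 30.0 | 39.9 |
| 40.0 | 88.1 | 40.0 | 49.7 |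
| 50.0 | 95.0 | 50.0 | 64.6 |

(each reading ± 1 percentage point)

- the analysis behind the earlier runs scatters by 1 percentage point, standard deviation
- at the start none of the gas phase is in solution

- ochre: doubling the amount of free catalyst, all else as stated
- blue: doubling the saturation concentration of gas phase, all else as stated
- red: doubling the transfer coefficient of the gas phase, all else as stated

* how much target there is at 2.5 d, in percent of the starting material charged
* concentration of dissolved gas in solution at 15 h, in percent of saturation
* the change that raises the amount of target at 2.5 d, in percent of the starting material charged most ("none" if none brings more than 2 percentage points) (ochre / blue / red / none)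
* amount of target at 2.5 d, in percent of the starting material charged, after red

Both runs climb about straight through their early readings, so I read one slope from each. Saturday's run reaches 48.6 % at 20.0 h, which is 1.63 mM h⁻¹, and Thursday's run reaches 64.6 % at 50.0 h, which is 1.94 mM h⁻¹. Thursday's charge is about twice Saturday's, and its catalyst moves with it as mol%, yet its slope is 1.19 times as steep, so in these two runs the slope follows the charge only weakly. Interpolating on the charge gives 1.75 mM h⁻¹ for the flask; this is its filling rate, the rise of c(target) per hour on the straight part.

I draw the flask's curve as a line at that slope, which crosses half the charge at 28.6 h. On that line it meets the full charge at 57.1 h, the knee, which comes 2.90 h before the asked time. Saturday's knee, reckoned the same way, falls at 41.2 h, and that run read 88.1 % at 40.0 h and 95.0 % at 50.0 h, so the curve rounds off below the full charge. Those two readings lie on either side of the same distance past the knee, so I reckon the flask lands between them.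

The forecast says 91 %, which lies in that span, with 18 % of saturation at 15 h, blue as the best change and 98 % after red: “Doubling saturation raises both transfer and kinetics, so blue is best.”

The flask gives 95.3 %, just above my span, and 96.2 % after red, with dissolved gas at 2.06 % of saturation at 15 h.

    gas phase ⇌ dissolved gas, rate k1*(csat - [dissolved gas]) (kL = 1.00 × 10⁻⁵ s⁻¹)
    starting material + dissolved gas → uncatalysed product (k = 2.50 × 10⁻⁴ M⁻¹ s⁻¹)
    free catalyst + impurity → spent catalyst (k = 34.0 M⁻¹ s⁻¹)
    starting material + dissolved gas + free catalyst → free catalyst + target (k = 9.00 M⁻² s⁻¹)

The best change is ochre, worth 2.9 percentage points against 0.86 points for blue and 0.86 points for red. At the asked time the flask holds 3.78 % as uncatalysed product, more than the 0.894 % of starting material left. The filling rate over 1.25 d gives 52.5 %, and the flask stands at 55.1 %.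

Read at 15 h instead, the same flask should hold, by the filling rate, 26.3 %. The computed reading is 27.5 %.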